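Compound numbers are those of the list after the steps; 33 is the target. C-k is the ketal carbon of ring C, C-q the quaternary ether carbon of ring D, and C-c the carbinol carbon of ring D.

## Analysis of the target

Target 33 is an octacycle made of two chlorinated naphthalene-derived halves held roughly at right angles: arene ring A fused to ring C (an epoxy ketone ring), and arene ring B fused to ring D (an epoxy carbinol ring). The halves are joined twice: by a C–C bond from ring A to C-q, and through C-k, which carries the ring B phenol oxygen and an oxygen that bridges to C-q, so that a five-membered ether ring and a 1,3-dioxin ring share the C-k–O–C-q unit. There are seven stereocentres: C-k (S), C-q (S), the ring D oxirane carbons (R,R), C-c (S), and the ring C oxirane carbons (R next to C-k, S next to the ketone). C-k is fixed by C-q through the bicyclic bridge; both oxiranes lie on the side of the bridging oxygen (opposite the aryl ether oxygen in ring C, opposite the ring A carbon in ring D); the carbinol hydroxyl is trans to the ring D oxirane. Sensitive functions are the two epoxides, the acid-labile bridged ketal, an ortho-hydroxybenzylic alcohol, two chelated chlorophenols and the aryl chlorides. The difficulty is that the halves are nearly alike yet differ in oxidation level (ketone against carbinol) and in attachment (C–C at C-q, C–O at C-k), so late steps must tell two similar rings apart while a quaternary carbinol is set as one enantiomer. The route rests on ring D: C-q and C-c are both benzylic, both oxygenated and ortho to each other on ring B, so they are the two ends of a dioxygenated ortho-quinodimethane, and a benzocyclobutenone is the stable form in which that diene can be carried.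

## Retrosynthetic reasoning

**33 to 32.** The two C–O bonds of the ring C oxirane are cut first, giving enone 32. Keeping ring C as an enone until the end is what separates the two carbonyl groups. Forward, a peroxide anion has to add to the enone face away from the axial aryl ether oxygen and ring B.

**32 to 31.** The C–H bond at C-c is cut, giving epoxy ketone 31. In 31 the ring D carbonyl is an α,β-epoxy aryl ketone and the ring C carbonyl is a cross-conjugated aryl enone, so a hydride donor can distinguish them; with two epoxy ketones it could not. Forward, hydride must arrive on the oxirane face.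

**31 to 29 (through 30).** Both C–O bonds at C-k are cut. The bridged core then becomes a naphthoquinone with a tertiary alcohol in the peri position and a phenol on ring B. Forward, acid must remove three methoxymethyl ethers and close the ketal while an epoxy ketone is present. This fixes the protecting groups: all three phenol oxygens are methoxymethyl ethers, because a methyl ether could only be removed by a strong Lewis acid, which an oxirane does not survive.

**29 to 28.** The quinone is traced to the 1,4-dimethoxynaphthalene ring. Oxidation comes before deprotection because a free ring B hydroquinone would be oxidised first. In 28 ring B is capped and deactivated by its acyl group and chlorine.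

**28 to 27.** The ring D oxirane is cut to the enone. It is installed before the bridge because the free tertiary hydroxyl of 27 can steer the peroxide to its own face, and because this turns the ring D carbonyl into an epoxy ketone before ring C becomes an enone.

**27 to 26 to 25.** The ketone returns to its dioxolane and the vinyl C–H to a C–S bond. The sulfone only activates the dienophile and is removed once ring D exists.

**25 to 9, 20 and 21.** Three C–C bonds are cut: C-q to ring A, and both bonds of the two-carbon unit of ring D. This divides the target between its halves and builds ring D at the ketone level. Forward, aryllithium addition, ring opening and capture by 21 must occur in one flask, and the chiral ketal must control the face.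

**20 to 19, then 19 to 11 and 15.** The C–Cl bond is cut first. Without chlorine the aryne 17 is symmetrical and a single monoketal 19 can form; an aryne flanked by two alkoxy groups and carrying chlorine would give regioisomers. Chlorine returns by electrophilic substitution on 19, where the ketone has made the two alkoxy groups unequal. The four-membered ring of 19 is cut to 17 (from 11, from 10) and ketene silyl acetal 15 (from 14, from 12 and 13), which delivers both cyclobutene carbons at the dione monoketal level with the diol attached.

**9 to 8, 7, 6, 5, then 1 and 2.** The halogens are placed by a free naphthol (bromine para, chlorine ortho). A hydroxynaphthoquinone would halogenate on the quinone ring instead. Naphthol 6 comes from oxabicycle 5, the adduct of aryne 4 (from 1) and furan 2.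

## Alternatives that were turned down

**Alternative 1:** The bond between C-k and the bridging oxygen is cut, which leads back to the tertiary alcohol A1 at C-q, in which C-k is a benzylic ether C–H inside a seven-membered ring. Forward, PhI(OAc)2 and iodine under visible light give the hypoiodite and then the alkoxy radical; 1,5-hydrogen transfer across the peri positions, oxidation of the carbon radical and capture by the same oxygen would turn A1 into the bridged ketal A2 with ring C still saturated.
- For: the ketal forms late and without acid, and the ring D epoxide and protected carbinol are already present, so the two carbonyls never need to be distinguished. On these two points it is stronger than the chosen route.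
- Against: A1 needs the aryl–carbon bond, a benzylic aryl ether, the quaternary carbinol as one enantiomer and the ring D epoxy carbinol, each made separately. The tertiary alkoxy radical sits between two arenes and an oxirane and can fragment instead of abstracting hydrogen. Ring C still needs dehydrogenation and epoxidation after the key step.
- Comparison: the chosen route makes the aryl–carbon bond, the quaternary carbinol and ring D in one operation from two simple arenes, and separates the carbonyls by timing.

**Alternative 2:** Only the ring D epoxide and C-q are addressed: the two oxirane C–O bonds of the spirolactone epoxy enone A4 are cut, which leads to the achiral dienone A3 as substrate. Forward, H2O2 with a cinchona-derived primary amine salt epoxidises one of the two enantiotopic enone double bonds of A3 and gives A4 as one enantiomer.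
- For: absolute configuration comes from a catalyst in a well-precedented reaction on a readily made achiral substrate. Here it is clearly stronger than the chosen route, whose facial control by a remote ketal is not assured.
- Against: A4 holds only ring A, the five-membered ring at the lactone level and the six carbons of ring D. Ring B must still be annulated onto the remaining enone with both oxygens and chlorine, and the lactone carbonyl turned into C-k with all of ring C attached, in the presence of an epoxy enone. That is a long linear sequence.
- Comparison: the chosen route is convergent and brings ring B and ring C fully formed; its auxiliary at least makes the two products of the key step separable diastereomers.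

**Alternative 3:** The aryl–oxygen bond at C-k is cut back to an aryl–carbon bond, giving the C2-symmetric diol A5 with a central six-membered carbocycle. Forward, H2O2 and BF3·OEt2 convert one of the two homotopic tertiary alcohols of A5 into the hydroperoxide; the ring B carbon para to methoxyl migrates to oxygen and the other hydroxyl captures the oxocarbenium ion, giving the bridged ketal A6 with two dihydronaphthalene rings.
- For: the precursor is symmetrical and suits two-directional synthesis; either alcohol may react; the symmetrical skeleton becomes the unsymmetrical C–C/C–O linkage in one step. In precursor simplicity it is stronger than the chosen route.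
- Against: both alcohols are doubly benzylic and ionisable, so a second rearrangement or dehydration of the central ring competes. A6 has two plain dihydronaphthalene rings; each needs benzylic oxidation with alkene transposition and epoxidation, and the rings must then be differentiated as ketone and carbinol. The methyl ethers must be removed in the presence of epoxides. The configuration of A5 needs its own solution.
- Comparison: the chosen route delivers ring D at the ketone level and ring C as a masked quinone, so the late redox work is one oxidation, one reduction and two epoxidations.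

Key step: step 11

Assumption: one enantiomer of the ketal is the matched auxiliary for the S configuration at C-q in 25; the diol enantiomer that supplies it is chosen by trial.

## Route

Step 1
Reactants: 1 2-chloro-1,4-dimethoxybenzene; 2 furan
Product: 5 5,8-dimethoxy-1,4-dihydro-1,4-epoxynaphthalene, via aryllithium 3 (not isolated), via aryne 4 (not isolated)
Conditions: LiN(i-Pr)2, THF, furan (excess), −78 °C → rt
Reagents that add atoms: none
Why: Deprotonation between chlorine and methoxyl and loss of LiCl give the symmetrical aryne 4, which furan traps by [4+2] cycloaddition; the symmetry removes any regiochemical question.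

Step 2
Reactants: 5 5,8-dimethoxy-1,4-dihydro-1,4-epoxynaphthalene
Product: 6 5,8-dimethoxynaphthalen-1-ol
Conditions: conc. HCl (cat.), MeOH, rt
Reagents that add atoms: none
Why: Acid-catalysed opening of the oxygen bridge and aromatisation (isomerisation of 1,4-epoxy-1,4-dihydronaphthalenes to 1-naphthols); symmetry allows only one naphthol.

Step 3
Reactants: 6 5,8-dimethoxynaphthalen-1-ol
Product: 7 4-bromo-5,8-dimethoxynaphthalen-1-ol
Conditions: NBS (1.0 equiv), MeCN, −20 → 0 °C
Reagents that add atoms: N-bromosuccinimide, O=C1CCC(=O)N1Br
Why: Electrophilic aromatic bromination; the free naphthol hydroxyl outranks the methyl ethers as a director and sends bromine to its para α-position, which a peri alkoxy group does not block (compare the para-bromination of 1,5-dialkoxynaphthalenes).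

Step 4
Reactants: 7 4-bromo-5,8-dimethoxynaphthalen-1-ol
Product: 8 4-bromo-2-chloro-5,8-dimethoxynaphthalen-1-ol
Conditions: SO2Cl2 (1.05 equiv), CH2Cl2, 0 °C
Reagents that add atoms: sulfuryl chloride, ClS(Cl)(=O)=O
Why: Electrophilic aromatic chlorination; with the para position blocked, the ortho carbon is the only activated site of the naphthol ring.

Step 5
Reactants: 8 4-bromo-2-chloro-5,8-dimethoxynaphthalen-1-ol
Product: 9 5-bromo-7-chloro-1,4-dimethoxy-8-(methoxymethoxy)naphthalene
Conditions: NaH, MOMCl, DMF, 0 °C → rt
Reagents that add atoms: chloromethyl methyl ether, COCCl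
Why: O-Alkylation of the naphthoxide; the acetal is chosen because this oxygen must later be freed by acid while an epoxide is present.

Step 6
Reactants: 10 2-chlorobenzene-1,4-diol
Product: 11 2-chloro-1,4-bis(methoxymethoxy)benzene
Conditions: NaH, MOMCl, DMF, 0 °C → rt
Reagents that add atoms: chloromethyl methyl ether, COCCl
Why: Double O-alkylation; the acetals survive the strong bases that follow and do not migrate to a neighbouring alkoxide as a silyl group would.

Step 7
Reactants: 12 methyl dimethoxyacetate; 13 threo-butane-2,3-diol (one enantiomer, of the sense that gives S at C-q in 25)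
Product: 14 methyl trans-4,5-dimethyl-1,3-dioxolane-2-carboxylate
Conditions: p-TsOH (cat.), toluene, 110 °C, MeOH distilled off
Reagents that add atoms: none
Why: Acid-catalysed transacetalisation driven by removal of methanol; the diol is C2-symmetric, so the acetal carbon is not a stereocentre.

Step 8
Reactants: 14 methyl trans-4,5-dimethyl-1,3-dioxolane-2-carboxylate
Product: 15 tert-butyl[(trans-4,5-dimethyl-1,3-dioxolan-2-ylidene)(methoxy)methoxy]dimethylsilane
Conditions: LiN(i-Pr)2, THF, −78 °C; t-BuMe2SiCl, DMPU, −78 °C → rt
Reagents that add atoms: tert-butyldimethylsilyl chloride, CC(C)(C)[Si](C)(C)Cl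
Why: O-Silylation of the ester enolate gives the ketene silyl acetal; the C2 axis of the dioxolane lies along the double bond, so there are no geometric isomers.

Step 9
Reactants: 11 2-chloro-1,4-bis(methoxymethoxy)benzene; 15 ketene silyl acetal
Product: 19 2,5-bis(methoxymethoxy)-trans-4',5'-dimethylspiro[bicyclo[4.2.0]octa-1,3,5-triene-7,2'-[1,3]dioxolan]-8-one, via aryllithium 16 (not isolated), via aryne 17 (not isolated), via cycloadduct 18 (not isolated)
Conditions: s-BuLi, THF, −78 °C; 15 (2.5 equiv), −78 → −20 °C; then Bu4NF, AcOH, THF, 0 °C
Reagents that add atoms: none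
Why: Ortho-lithiation between chlorine and the acetal oxygen and loss of LiCl give the symmetrical aryne 17, which undergoes [2+2] cycloaddition with the electron-rich ketene silyl acetal. Buffered fluoride removes the silyl group and the hemiketal collapses to the ketone while the dioxolane stays; because 17 is symmetrical only one monoketal can form.

Step 10
Reactants: 19 dione monoketal
Product: 20 4-chloro-2,5-bis(methoxymethoxy)-trans-4',5'-dimethylspiro[bicyclo[4.2.0]octa-1,3,5-triene-7,2'-[1,3]dioxolan]-8-one
Conditions: NCS, DMF, 40 °C
Reagents that add atoms: N-chlorosuccinimide, O=C1CCC(=O)N1Cl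
Why: Electrophilic aromatic chlorination; the alkoxy group ortho to the ketone is tied up in conjugation with it, so the other alkoxy group directs to its only free ortho position, para to the acyl-bearing carbon, as in halogenation of 2,5-dialkoxybenzaldehydes.

Step 11
Reactants: 9 5-bromo-7-chloro-1,4-dimethoxy-8-(methoxymethoxy)naphthalene; 20 chlorinated dione monoketal; 21 ethynyl p-tolyl sulfone
Product: 25 (4S)-7-chloro-4-[3-chloro-5,8-dimethoxy-4-(methoxymethoxy)naphthalen-1-yl]-5,8-bis(methoxymethoxy)-trans-4',5'-dimethyl-3-(4-methylbenzenesulfonyl)-4H-spiro[naphthalene-1,2'-[1,3]dioxolan]-4-ol, via aryllithium 22 (not isolated), via lithium benzocyclobutenoxide 23 (not isolated), via ortho-quinodimethane enolate 24 (not isolated)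
Conditions: 9, t-BuLi (2.0 equiv), THF, −78 °C; 20, −78 °C; 21 (3 equiv), −78 → 0 °C; AcOH
Reagents that add atoms: none
Why: Bromine–lithium exchange gives 22, which adds to the only ketone of 20 to give 23; the oxy-anion lowers the barrier to conrotatory 4π opening, oxygen turning outward, and gives 24, an extended enolate with a ketene acetal terminus. The acetal terminus adds to the unsubstituted carbon of 21 and the α-sulfonyl vinyl anion closes on the diaryl ketone carbon (6-exo-trig), the stepwise limit of a [4+2] cycloaddition, driven by loss of ring strain and recovery of the arene. The closest known reaction type is anion-accelerated opening of benzocyclobutenols with Diels–Alder capture of the α-oxy-ortho-quinodimethane by electron-poor alkenes and alkynes, together with aryllithium addition to benzocyclobutenedione monoketals. Ring D is the only ring closed, by C–C bond formation at C-q. C-q is the only new stereocentre and is set in that closure: the lithium alkoxide can bridge to one of the two ketal oxygens across the forming ring, and the two arrangements differ in whether a dioxolane methyl faces the peri acetal oxygen of ring B or the small vinylic hydrogen. Regioselectivity (sulfone next to C-q) follows from the polarity of both partners and is erased in step 12. Chemoselectivity needs C–C bond formation to outrun proton transfer from the acetylenic C–H, which is why 21 is added cold, in excess, and only after 22 has been consumed. The auxiliary makes the two possible products diastereomers, so they can be separated if induction is incomplete.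

Step 12
Reactants: 25 vinyl sulfone carbinol
Product: 26 (4S)-7-chloro-4-[3-chloro-5,8-dimethoxy-4-(methoxymethoxy)naphthalen-1-yl]-5,8-bis(methoxymethoxy)-trans-4',5'-dimethyl-4H-spiro[naphthalene-1,2'-[1,3]dioxolan]-4-ol
Conditions: Na/Hg (6% Na), Na2HPO4, MeOH–THF, −20 °C
Reagents that add atoms: none
Why: Reductive desulfonylation of a vinyl sulfone by electron transfer, with protonation of the vinyl anion by methanol; buffer and low temperature protect the aryl chlorides and C-q is untouched.

Step 13
Reactants: 26 desulfonylated ketal
Product: 27 (4S)-7-chloro-4-[3-chloro-5,8-dimethoxy-4-(methoxymethoxy)naphthalen-1-yl]-4-hydroxy-5,8-bis(methoxymethoxy)naphthalen-1(4H)-one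
Conditions: 0.5 M HCl, THF–H2O, 0 °C → rt
Reagents that add atoms: water, O
Why: Hydrolysis of an allylic, benzylic ketal, which ionises to an oxocarbenium ion much faster than aryl methoxymethyl ethers cleave; once the enone exists, ionisation at C-q is disfavoured by the conjugated carbonyl.

Step 14
Reactants: 27 ring D enone
Product: 28 (2S,3R,4S)-7-chloro-4-[3-chloro-5,8-dimethoxy-4-(methoxymethoxy)naphthalen-1-yl]-2,3-epoxy-4-hydroxy-5,8-bis(methoxymethoxy)-3,4-dihydronaphthalen-1(2H)-one
Conditions: t-BuOOH, benzyltrimethylammonium hydroxide (cat.), THF, 0 °C
Reagents that add atoms: tert-butyl hydroperoxide, CC(C)(C)OO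
Why: Weitz–Scheffer nucleophilic epoxidation; the peroxide anion adds to the β-carbon on the face of the tertiary hydroxyl (hydrogen-bond delivery) and away from the bulky naphthyl group, which sets both oxirane carbons cis to the C-q oxygen; ring C is still an arene and is inert.

Step 15
Reactants: 28 ring D epoxy ketone
Product: 29 (2S,3R,4S)-7-chloro-4-[3-chloro-4-(methoxymethoxy)-5,8-dioxo-5,8-dihydronaphthalen-1-yl]-2,3-epoxy-4-hydroxy-5,8-bis(methoxymethoxy)-3,4-dihydronaphthalen-1(2H)-one
Conditions: (NH4)2Ce(NO3)6 (2.5 equiv), MeCN–H2O, 0 °C
Reagents that add atoms: water, O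
Why: Oxidative demethylation of the 1,4-dimethoxynaphthalene ring to the quinone; ring B is harder to oxidise because it is a benzene ring carrying an acyl group and chlorine. The quinone may rest as its cyclic hemiketal with the peri tertiary hydroxyl, which does not matter for step 16.

Step 16
Reactants: 29 naphthoquinone
Product: 31 bridged ketal bearing the ring C enone beside the ring D epoxy ketone, via triphenol 30 (not isolated)
Conditions: CF3CO2H–CH2Cl2 (1:3), 0 °C → rt
Reagents that add atoms: none
Why: Acidolysis of the three aryl methoxymethyl ethers, then intramolecular ketalisation: the tertiary hydroxyl adds to the peri quinone carbonyl (five-membered ring) and the ring B phenol closes the six-membered ring on the oxocarbenium ion. C-k is set by C-q because only one bridged geometry can close; α,β-epoxy ketones are deactivated toward acid opening and tolerate this acid.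

Step 17
Reactants: 31 bridged epoxy ketone
Product: 32 bridged ketal bearing the ring C enone beside the ring D epoxy carbinol
Conditions: RuCl[(R,R)-TsDPEN](p-cymene) (5 mol %), HCO2H–Et3N (5:2), CH2Cl2, 0 °C
Reagents that add atoms: none
Why: Noyori–Ikariya asymmetric transfer hydrogenation of an aryl ketone; the α,β-epoxy aryl ketone is more electrophilic than the cross-conjugated aryl enone of ring C, which is the basis of chemoselectivity. The (R,R) catalyst is chosen by analogy with 1-tetralone (aryl against alkyl recognition) to deliver hydride to the face carrying the oxirane oxygen, giving the hydroxyl trans to the oxirane (S at C-c, since the oxirane carbon outranks the aryl carbon).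

Step 18
Reactants: 32 ring D epoxy carbinol
Product: 33 target CNP0289684.3
Conditions: t-BuOOH, 1,5,7-triazabicyclo[4.4.0]dec-5-ene, CH2Cl2, 0 °C
Reagents that add atoms: tert-butyl hydroperoxide, CC(C)(C)OO
Why: Weitz–Scheffer epoxidation of the remaining enone; the peroxide adds to the β-carbon next to C-k from the face opposite the axial aryl ether oxygen and ring B, which places the oxirane on the side of the bridging oxygen (R next to C-k, S next to the ketone). The ring D epoxy carbinol has no electrophilic alkene and is left alone.

## Compound list

1 | 2-chloro-1,4-dimethoxybenzene | COc1ccc(OC)c(Cl)c1 | starting material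
2 | furan | c1ccoc1 | starting material
3 | 2-chloro-3-lithio-1,4-dimethoxybenzene | COc1ccc(OC)c([Li])c1Cl | intermediate
4 | 3,6-dimethoxybenzyne | COC1=CC=C(OC)C#C1 | intermediate
5 | 5,8-dimethoxy-1,4-dihydro-1,4-epoxynaphthalene | COc1ccc(OC)c2C3C=CC(O3)c12 | intermediate
6 | 5,8-dimethoxynaphthalen-1-ol | COc1ccc(OC)c2c(O)cccc12 | intermediate
7 | 4-bromo-5,8-dimethoxynaphthalen-1-ol | COc1ccc(OC)c2c(O)ccc(Br)c12 | intermediate
8 | 4-bromo-2-chloro-5,8-dimethoxynaphthalen-1-ol | COc1ccc(OC)c2c(O)c(Cl)cc(Br)c12 | intermediate
9 | 5-bromo-7-chloro-1,4-dimethoxy-8-(methoxymethoxy)naphthalene | COc1ccc(OC)c2c(OCOC)c(Cl)cc(Br)c12 | intermediate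
10 | 2-chlorobenzene-1,4-diol (2-chlorohydroquinone) | Oc1ccc(O)c(Cl)c1 | starting material
11 | 2-chloro-1,4-bis(methoxymethoxy)benzene | COCOc1ccc(OCOC)c(Cl)c1 | intermediate
12 | methyl dimethoxyacetate | COC(OC)C(=O)OC | starting material
13 | threo-butane-2,3-diol (one enantiomer; drawn without its configuration, here and in the dioxolanes made from it) | CC(O)C(C)O | starting material
14 | methyl trans-4,5-dimethyl-1,3-dioxolane-2-carboxylate | COC(=O)C1OC(C)C(C)O1 | intermediate
15 | tert-butyl[(trans-4,5-dimethyl-1,3-dioxolan-2-ylidene)(methoxy)methoxy]dimethylsilane | COC(O[Si](C)(C)C(C)(C)C)=C1OC(C)C(C)O1 | intermediate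
16 | 2-chloro-3-lithio-1,4-bis(methoxymethoxy)benzene | COCOc1ccc(OCOC)c([Li])c1Cl | intermediate
17 | 3,6-bis(methoxymethoxy)benzyne | COCOC1=CC=C(OCOC)C#C1 | intermediate
18 | [2+2] cycloadduct, mixed methyl silyl ketal of 19 (both epimers at the silyloxy carbon) | COCOc1ccc(OCOC)c2c1C(OC)(O[Si](C)(C)C(C)(C)C)C21OC(C)C(C)O1 | intermediate
19 | 2,5-bis(methoxymethoxy)-trans-4',5'-dimethylspiro[bicyclo[4.2.0]octa-1,3,5-triene-7,2'-[1,3]dioxolan]-8-one | O=C1c2c(OCOC)ccc(OCOC)c2C12OC(C)C(C)O2 | intermediate
20 | 4-chloro-2,5-bis(methoxymethoxy)-trans-4',5'-dimethylspiro[bicyclo[4.2.0]octa-1,3,5-triene-7,2'-[1,3]dioxolan]-8-one | O=C1c2c(OCOC)cc(Cl)c(OCOC)c2C12OC(C)C(C)O2 | intermediate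
21 | ethynyl p-tolyl sulfone | C#CS(=O)(=O)c1ccc(C)cc1 | starting material
22 | [3-chloro-5,8-dimethoxy-4-(methoxymethoxy)naphthalen-1-yl]lithium | [Li]c1cc(Cl)c(OCOC)c2c(OC)ccc(OC)c12 | intermediate
23 | lithium alkoxide of the adduct of 22 and 20 (both epimers at the carbinolate carbon) | [Li+].[O-]C1(c3cc(Cl)c(OCOC)c4c(OC)ccc(OC)c34)c2c(OCOC)cc(Cl)c(OCOC)c2C12OC(C)C(C)O2 | intermediate
24 | ortho-quinodimethane lithium enolate, oxygen outward, ketene acetal at the other terminus | [Li+].[O-]/C(c2cc(Cl)c(OCOC)c3c(OC)ccc(OC)c23)=C1\C(OCOC)=CC(Cl)=C(OCOC)C1=C1OC(C)C(C)O1 | intermediate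
25 | (4S)-7-chloro-4-[3-chloro-5,8-dimethoxy-4-(methoxymethoxy)naphthalen-1-yl]-5,8-bis(methoxymethoxy)-trans-4',5'-dimethyl-3-(4-methylbenzenesulfonyl)-4H-spiro[naphthalene-1,2'-[1,3]dioxolan]-4-ol | COc1ccc(OC)c2c(OCOC)c(Cl)cc(c12)[C@@]1(O)C(S(=O)(=O)c3ccc(C)cc3)=CC3(OC(C)C(C)O3)c3c(OCOC)c(Cl)cc(OCOC)c31 | intermediate
26 | (4S)-7-chloro-4-[3-chloro-5,8-dimethoxy-4-(methoxymethoxy)naphthalen-1-yl]-5,8-bis(methoxymethoxy)-trans-4',5'-dimethyl-4H-spiro[naphthalene-1,2'-[1,3]dioxolan]-4-ol | COc1ccc(OC)c2c(OCOC)c(Cl)cc(c12)[C@@]1(O)C=CC3(OC(C)C(C)O3)c3c(OCOC)c(Cl)cc(OCOC)c31 | intermediate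
27 | (4S)-7-chloro-4-[3-chloro-5,8-dimethoxy-4-(methoxymethoxy)naphthalen-1-yl]-4-hydroxy-5,8-bis(methoxymethoxy)naphthalen-1(4H)-one | COc1ccc(OC)c2c(OCOC)c(Cl)cc(c12)[C@@]1(O)C=CC(=O)c3c(OCOC)c(Cl)cc(OCOC)c31 | intermediate
28 | (2S,3R,4S)-7-chloro-4-[3-chloro-5,8-dimethoxy-4-(methoxymethoxy)naphthalen-1-yl]-2,3-epoxy-4-hydroxy-5,8-bis(methoxymethoxy)-3,4-dihydronaphthalen-1(2H)-one (oxirane cis to the 4-hydroxyl) | COc1ccc(OC)c2c(OCOC)c(Cl)cc(c12)[C@@]1(O)[C@@H]2O[C@@H]2C(=O)c3c(OCOC)c(Cl)cc(OCOC)c31 | intermediate
29 | (2S,3R,4S)-7-chloro-4-[3-chloro-4-(methoxymethoxy)-5,8-dioxo-5,8-dihydronaphthalen-1-yl]-2,3-epoxy-4-hydroxy-5,8-bis(methoxymethoxy)-3,4-dihydronaphthalen-1(2H)-one | O=C1C=CC(=O)c2c(OCOC)c(Cl)cc(c12)[C@@]1(O)[C@@H]2O[C@@H]2C(=O)c3c(OCOC)c(Cl)cc(OCOC)c31 | intermediate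
30 | (2S,3R,4S)-7-chloro-4-(3-chloro-4-hydroxy-5,8-dioxo-5,8-dihydronaphthalen-1-yl)-2,3-epoxy-4,5,8-trihydroxy-3,4-dihydronaphthalen-1(2H)-one | O=C1C=CC(=O)c2c(O)c(Cl)cc(c12)[C@@]1(O)[C@@H]2O[C@@H]2C(=O)c3c(O)c(Cl)cc(O)c31 | intermediate
31 | bridged ketal with ring C enone and ring D epoxy ketone, both phenols free (C-k R, C-q S, ring D oxirane carbons R next to C-q and S next to the ketone) | O=C1c2c(O)c(Cl)cc3c2[C@@]2(Oc4cc(Cl)c(O)c5c4[C@]3(O2)[C@@H]2O[C@@H]2C5=O)C=C1 | intermediate
32 | bridged ketal with ring C enone and ring D epoxy carbinol (C-k R, C-q S, ring D oxirane R,R, C-c S; hydroxyl trans to the oxirane) | O=C1c2c(O)c(Cl)cc3c2[C@@]2(Oc4cc(Cl)c(O)c5c4[C@]3(O2)[C@@H]2O[C@@H]2[C@H]5O)C=C1 | intermediate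
33 | CNP0289684.3 (C-k S, C-q S, ring D oxirane R,R, C-c S, ring C oxirane R next to C-k and S next to the ketone) | O=C1c2c(O)c(Cl)cc3c2[C@@]2(Oc4cc(Cl)c(O)c5c4[C@]3(O2)[C@@H]2O[C@@H]2[C@H]5O)[C@@H]2O[C@H]12 | target

## Step count and weak points

Total: 18 steps. Longest linear sequence: 13 steps (steps 1–5, then 11–18). The other branch (steps 7–10, then 11–18) is 12.

**Step 11 (key step).** Two things can go wrong. Proton transfer from the acetylenic C–H of 21 to the alkoxide 23 or the ring-opened anion 24, or addition of the alkoxide oxygen to 21, may consume the diene before a C–C bond forms; both anions are strong bases and 21 is a good acceptor for oxygen nucleophiles. Facial selectivity may also be poor, because the dioxolane is four atoms from the new stereocentre. Fallback, from 9 and 20 back to 25: the adduct of 22 and 20 is protonated at −78 °C and the benzocyclobutenol F1 is isolated. Heating F1 with 21 in toluene opens the four-membered ring thermally to the neutral hydroxy-ortho-quinodimethane, which undergoes Diels–Alder addition with the same regiochemistry and no base present; the diastereomers of 25 are then separated by chromatography.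

**Step 17.** Hydride may be delivered to the wrong face, or the ring C enone may also be reduced. The substrate's own preference is attack opposite the oxirane oxygen, so the catalyst has to override it, and formic acid is in excess. Fallback, from 31 back to 32: NaBH4 at −78 °C reduces the epoxy ketone under substrate control and gives the cis-epoxy alcohol F2 with the hydroxyl on the oxirane face. Ac2O and K2CO3 in acetone acetylate both phenols of F2 and give the diacetate F3 with the carbinol still free. Mitsunobu reaction of F3 with 4-nitrobenzoic acid, Ph3P and diisopropyl azodicarboxylate inverts the carbinol and gives the trans 4-nitrobenzoate F4 as the last intermediate; K2CO3 in methanol then removes all three esters of F4 to give 32.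

**Step 16.** The oxirane may be opened by trifluoroacetate, the strained bridge may close incompletely, or the formaldehyde equivalent released from the acetals may alkylate the free hydroquinone ring. Fallback, from 29 back to 31: the acetals are exchanged under buffered, non-protic conditions (Me3SiOTf, 2,2'-bipyridyl, then water) and triphenol 30 is isolated. Trimethyl orthoformate with pyridinium tosylate converts 30 into the cyclic methyl ketal F5 through the five-membered hemiketal. Warming F5 with pyridinium tosylate in toluene, with removal of methanol, closes the dioxin ring by transketalisation to 31.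

**Step 13.** The tertiary, doubly benzylic, allylic carbinol may ionise before the ketal has hydrolysed, which would scramble C-q or transpose the allylic system; the electron-rich naphthyl group stabilises that cation. Fallback, from 25 back to 27: the ketal of 25 is hydrolysed at the sulfone stage, where the sulfonyl group disfavours the cation, and the β-sulfonyl enone F6 is obtained with C-q intact. [(Ph3P)CuH]6 then adds hydride to the sulfonyl-bearing β-carbon of F6 and the copper enolate expels sulfinate, giving 27.

**Step 9.** The aryne may be consumed by unreacted aryllithium or alkyllithium, or the cycloaddition with the tetra-oxygenated ketene acetal may be inefficient. Fallback, from 1 back to 19: aryne 4 is generated from 1 with NaNH2 in THF and trapped with 1,1-dimethoxyethylene; the resulting tetramethoxybenzocyclobutene F7 is hydrolysed with dilute HCl to the benzocyclobutenone F8 by loss of methanol. Treatment of F8 with NBS and a radical initiator gives the dibromo ketone F9 at the benzylic carbon, and AgOCOCF3 in aqueous MeCN converts F9 into the dimethoxybenzocyclobutenedione F10 in one operation. BCl3 removes both methyl groups of F10, each ortho to a carbonyl, to give the dihydroxy dione F11 as its boron chelate before work-up; NaH and MOMCl convert F11 into the bis(methoxymethoxy) dione F12 without touching the carbonyls. The bis(trimethylsilyl) ether of 13 with catalytic Me3SiOTf at −78 °C then ketalises one of the two equivalent carbonyls of F12 to give 19.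

Further compounds

F1 | step 11 | 4-chloro-8-[3-chloro-5,8-dimethoxy-4-(methoxymethoxy)naphthalen-1-yl]-2,5-bis(methoxymethoxy)-trans-4',5'-dimethylspiro[bicyclo[4.2.0]octa-1,3,5-triene-7,2'-[1,3]dioxolan]-8-ol (both epimers at C-8) | OC1(c3cc(Cl)c(OCOC)c4c(OC)ccc(OC)c34)c2c(OCOC)cc(Cl)c(OCOC)c2C12OC(C)C(C)O2
F2 | step 17 | C-c epimer of 32 (hydroxyl cis to the ring D oxirane) | O=C1c2c(O)c(Cl)cc3c2[C@@]2(Oc4cc(Cl)c(O)c5c4[C@]3(O2)[C@@H]2O[C@@H]2[C@@H]5O)C=C1
F3 | step 17 | diacetate of F2 at both phenols | O=C1c2c(OC(C)=O)c(Cl)cc3c2[C@@]2(Oc4cc(Cl)c(OC(C)=O)c5c4[C@]3(O2)[C@@H]2O[C@@H]2[C@@H]5O)C=C1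
F4 | step 17 | 4-nitrobenzoate of the diacetate of 32 (ester trans to the ring D oxirane) | O=C1c2c(OC(C)=O)c(Cl)cc3c2[C@@]2(Oc4cc(Cl)c(OC(C)=O)c5c4[C@]3(O2)[C@@H]2O[C@@H]2[C@H]5OC(=O)c2ccc(cc2)[N+](=O)[O-])C=C1
F5 | step 16 | cyclic methyl ketal of 30 between the peri quinone carbonyl and the tertiary hydroxyl (both epimers at the ketal carbon) | COC12C=CC(=O)c3c(O)c(Cl)cc(c31)[C@@]1(O2)[C@@H]2O[C@@H]2C(=O)c2c(O)c(Cl)cc(O)c21
F6 | step 13 | (4S)-7-chloro-4-[3-chloro-5,8-dimethoxy-4-(methoxymethoxy)naphthalen-1-yl]-4-hydroxy-5,8-bis(methoxymethoxy)-3-(4-methylbenzenesulfonyl)naphthalen-1(4H)-one | COc1ccc(OC)c2c(OCOC)c(Cl)cc(c12)[C@@]1(O)C(S(=O)(=O)c3ccc(C)cc3)=CC(=O)c3c(OCOC)c(Cl)cc(OCOC)c31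
F7 | step 9 | 2,5,7,7-tetramethoxybicyclo[4.2.0]octa-1,3,5-triene | COc1ccc(OC)c2c1CC2(OC)OC
F8 | step 9 | 2,5-dimethoxybicyclo[4.2.0]octa-1,3,5-trien-7-one | COc1ccc(OC)c2c1CC2=O
F9 | step 9 | 8,8-dibromo-2,5-dimethoxybicyclo[4.2.0]octa-1,3,5-trien-7-one | COc1ccc(OC)c2c1C(Br)(Br)C2=O
F10 | step 9 | 3,6-dimethoxybenzocyclobutenedione | COc1ccc(OC)c2c1C(=O)C2=O
F11 | step 9 | 3,6-dihydroxybenzocyclobutenedione | Oc1ccc(O)c2c1C(=O)C2=O
F12 | step 9 | 3,6-bis(methoxymethoxy)benzocyclobutenedione | COCOc1ccc(OCOC)c2c1C(=O)C2=O
A1 | alternative 1 | tertiary alcohol with seven-membered benzylic aryl ether, saturated ring C ketone and silyl-protected ring D epoxy carbinol (either epimer at the ether carbon) | O=C1c2c(OC(C)=O)c(Cl)cc3c2C(Oc4cc(Cl)c(OC(C)=O)c5c4[C@]3(O)[C@@H]2O[C@@H]2[C@H]5O[Si](C)(C)C(C)(C)C)CC1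
A2 | alternative 1 | bridged ketal with saturated ring C ketone | O=C1c2c(OC(C)=O)c(Cl)cc3c2[C@@]2(Oc4cc(Cl)c(OC(C)=O)c5c4[C@]3(O2)[C@@H]2O[C@@H]2[C@H]5O[Si](C)(C)C(C)(C)C)CC1
A3 | alternative 2 | achiral spirolactone dienone | O=C1C=CC2(OC(=O)c3cc(OC)c(Cl)cc32)C=C1
A4 | alternative 2 | spirolactone epoxy enone | O=C1C=C[C@]2(OC(=O)c3cc(OC)c(Cl)cc32)[C@@H]2O[C@H]12
A5 | alternative 3 | C2-symmetric cis-diol with central six-membered carbocycle | COc1c(Cl)cc2c3c1C=CC[C@]3(O)c1cc(Cl)c(OC)c4c1[C@]2(O)CC=C4
A6 | alternative 3 | bridged aryl ketal with two dihydronaphthalene rings | COc1c(Cl)cc2c3c1C=CC[C@]31Oc4cc(Cl)c(OC)c5c4[C@]2(O1)CC=C5
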